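**Assumption:** (E)-4-methylpent-2-enal, triethyl 4-phosphonocrotonate, ethyl (E)-4-oxobut-2-enoate and 2-amino-3-hydroxycyclopent-2-en-1-one hydrochloride are taken as catalogue chemicals.

## Retrosynthetic overview

1. The lower trienamide is cut at C5'–C6' by a Heck vinylation: a core carrying only a plain vinyl group at C4, plus the (2E,4E)-5-iodopentadienamide of the aminocyclopentenone.
2. The C2–N bond is cut by a Cu-catalysed amidation of an α-iodo-enone with the complete primary trienamide of the upper chain.
3. All three stereocentres come from one catalytic desymmetrising syn-epoxidation of prochiral 4-ethenyl-4-hydroxycyclohexa-2,5-dienone.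
4. That p-quinol comes from 4-methoxyphenol by oxidative dearomatisation to the mirror-symmetric quinone monoketal and vinyl Grignard addition.
5. Ring order: the carbocycle is the former benzene ring (dearomatised first), the oxirane is closed on it in the key step, and the cyclopentenone ring is bought.

## Route

**Step 1**
Reactants: 1 4-methoxyphenol
Product: 2 4,4-dimethoxycyclohexa-2,5-dien-1-one
Conditions: PhI(OAc)2 (1.1 equiv), MeOH, 0 °C to rt
Reagents that add atoms: methanol, CO
Why: Iodine(III) oxidation of the phenol and trapping of the phenoxenium-type intermediate at the para carbon by methanol (oxidative dearomatisation to the quinone monoketal) gives a mirror-symmetric dienone; no stereocentre.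

**Step 2**
Reactants: 2 4,4-dimethoxycyclohexa-2,5-dien-1-one; 3 vinylmagnesium bromide
Product: 5 4-ethenyl-4-hydroxycyclohexa-2,5-dien-1-one, via 1-ethenyl-4,4-dimethoxycyclohexa-2,5-dien-1-ol 4 (not isolated)
Conditions: CH2=CHMgBr (1.3 equiv), THF, −78 °C; then AcOH/H2O/THF, rt
Reagents that add atoms: water, O
Why: Grignard 1,2-addition to the cross-conjugated dienone carbonyl, then mild acid hydrolysis of the dimethyl ketal, gives the prochiral p-quinol; C4 carries two identical ring arms, so it is not yet a stereocentre.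

**Step 3 (key step)**
Reactants: 5 4-ethenyl-4-hydroxycyclohexa-2,5-dien-1-one
Product: 6 (1S,5S,6R)-5-ethenyl-5-hydroxy-7-oxabicyclo[4.1.0]hept-3-en-2-one
Conditions: 9-amino-9-deoxy-epi-quinine (10 mol %), TFA (20 mol %), 50% aq. H2O2 (1.1 equiv), 1,4-dioxane, 30 °C
Reagents that add atoms: hydrogen peroxide, OO
Why: Proposed new method: an iminium-catalysed Weitz–Scheffer epoxidation used as a desymmetrisation, in which the cinchona primary amine condenses with the dienone carbonyl, its protonated quinuclidine delivers H2O2 to one of the two enantiotopic β-carbons, and attack occurs on the face syn to the C4–OH (smaller than vinyl and H-bonding to the incoming peroxide), so C4, C5 and C6 are set together; the nucleophilic oxidant leaves the isolated vinyl group alone and the minor enantiomer is the one consumed faster to bis-epoxide, which raises ee; the closest known chemistry is amine-salt-catalysed asymmetric epoxidation of cyclohexenones with H2O2 and OH-directed syn nucleophilic epoxidation of p-quinols; the sense of induction is checked on the first run and the quinidine-derived pseudoenantiomer is used if it is opposite.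

**Step 4**
Reactants: 6 (1S,5S,6R)-5-ethenyl-5-hydroxy-7-oxabicyclo[4.1.0]hept-3-en-2-one
Product: 7 (1S,5S,6R)-5-ethenyl-5-hydroxy-3-iodo-7-oxabicyclo[4.1.0]hept-3-en-2-one
Conditions: I2 (2 equiv), DMAP (20 mol %), pyridine/CH2Cl2 1:1, 0 °C to rt, dark
Reagents that add atoms: iodine, II
Why: Johnson α-iodination (conjugate addition of pyridine/DMAP to the only enone, iodination of the enolate, elimination) puts iodine on C2; the epoxy-ketone side has no enone, the vinyl group does not add I2 irreversibly, and the stereocentres are untouched.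

**Step 5**
Reactants: 8 (E)-4-methylpent-2-enal; 9 triethyl 4-phosphonocrotonate
Product: 10 ethyl (2E,4E,6E)-8-methylnona-2,4,6-trienoate
Conditions: LiHMDS, THF, −78 °C; then 8, −78 to 0 °C
Reagents that add atoms: none
Why: Vinylogous Horner–Wadsworth–Emmons olefination, in which the stabilised allylic phosphonate anion reacts at its α-carbon with the aldehyde and gives the new C4=C5 bond E; a minor 4Z isomer is removed by chromatography or trace-I2 equilibration.

**Step 6**
Reactants: 10 ethyl (2E,4E,6E)-8-methylnona-2,4,6-trienoate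
Product: 11 (2E,4E,6E)-8-methylnona-2,4,6-trienamide
Conditions: AlMe3 (3 equiv), NH4Cl (3 equiv), toluene, 0 °C to rt; then 10, 50 °C; Rochelle-salt work-up
Reagents that add atoms: ammonium chloride, [NH4+].[Cl-]
Why: Weinreb-type aluminium-amide aminolysis (MeAl(Cl)NH2 formed in situ) converts the conjugated ester directly into the primary amide without adding to or isomerising the triene.

**Step 7**
Reactants: 7 (1S,5S,6R)-5-ethenyl-5-hydroxy-3-iodo-7-oxabicyclo[4.1.0]hept-3-en-2-one; 11 (2E,4E,6E)-8-methylnona-2,4,6-trienamide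
Product: 12 (2E,4E,6E)-N-[(1S,5S,6R)-5-ethenyl-5-hydroxy-2-oxo-7-oxabicyclo[4.1.0]hept-3-en-3-yl]-8-methylnona-2,4,6-trienamide
Conditions: CuI (20 mol %), N,N'-dimethylethylenediamine (40 mol %), Cs2CO3 (1.5 equiv), THF, rt to 45 °C, Ar, dark
Reagents that add atoms: none
Why: Goldberg-type Cu(I)/diamine C–N coupling of a vinyl iodide with a primary amide runs under mild conditions because the α-iodo-enone C–I bond is strongly activated; the syn OH/epoxide pair cannot undergo Payne rearrangement and no stereocentre is involved.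

**Step 8**
Reactants: 13 ethyl (E)-4-oxobut-2-enoate
Product: 14 ethyl (2E,4E)-5-iodopenta-2,4-dienoate
Conditions: CrCl2 (6 equiv), CHI3 (2 equiv), THF, 0 °C
Reagents that add atoms: iodoform, IC(I)I
Why: Takai olefination: the gem-dichromium species from CHI3/CrCl2 adds only to the aldehyde and eliminates to the (E)-vinyl iodide, leaving the enoate untouched.

**Step 9**
Reactants: 14 ethyl (2E,4E)-5-iodopenta-2,4-dienoate
Product: 15 (2E,4E)-5-iodopenta-2,4-dienoic acid
Conditions: LiOH·H2O, THF/H2O 3:1, 0 °C to rt; then 1 M HCl to pH 2–3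
Reagents that add atoms: lithium hydroxide, [Li+].[OH-]
Why: Ester saponification; the (E)-vinyl iodide has H and I cis, so anti-elimination to an enyne is not available and both alkene geometries are kept.

**Step 10**
Reactants: 15 (2E,4E)-5-iodopenta-2,4-dienoic acid; 16 2-amino-3-hydroxycyclopent-2-en-1-one hydrochloride
Product: 17 (2E,4E)-N-(2-hydroxy-5-oxocyclopent-1-en-1-yl)-5-iodopenta-2,4-dienamide
Conditions: EDC·HCl (1.2 equiv), HOBt (1.2 equiv), Et3N (3 equiv), DMF, 0 °C to rt
Reagents that add atoms: none
Why: Carbodiimide amide coupling; any O-acylation of the vinylogous acid funnels by O-to-N acyl shift to the thermodynamically preferred N-acyl enaminone.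

**Step 11**
Reactants: 12 (2E,4E,6E)-N-[(1S,5S,6R)-5-ethenyl-5-hydroxy-2-oxo-7-oxabicyclo[4.1.0]hept-3-en-3-yl]-8-methylnona-2,4,6-trienamide; 17 (2E,4E)-N-(2-hydroxy-5-oxocyclopent-1-en-1-yl)-5-iodopenta-2,4-dienamide
Product: 18 manumycin G
Conditions: Pd(OAc)2 (10 mol %), AgOAc (1.5 equiv), DMF, rt, Ar, dark
Reagents that add atoms: none
Why: Mizoroki–Heck vinylation under ligand-free, silver-promoted conditions: oxidative addition to the vinyl iodide with retention, insertion at the terminal carbon of the only monosubstituted alkene, and syn β-H elimination, which can only go toward the chain because C4 is quaternary, give the new E double bond (as for 2-methylbut-3-en-2-ol-type tertiary allylic alcohols); silver suppresses Pd–H isomerisation and the stereocentres are untouched.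

## Compound list

1 | 4-methoxyphenol | COc1ccc(O)cc1 | starting material
2 | 4,4-dimethoxycyclohexa-2,5-dien-1-one | COC1(OC)C=CC(=O)C=C1 | intermediate
3 | vinylmagnesium bromide | C=C[Mg]Br | starting material
4 | 1-ethenyl-4,4-dimethoxycyclohexa-2,5-dien-1-ol | COC1(OC)C=CC(O)(C=C)C=C1 | intermediate (not isolated)
5 | 4-ethenyl-4-hydroxycyclohexa-2,5-dien-1-one | O=C1C=CC(O)(C=C)C=C1 | intermediate
6 | (1S,5S,6R)-5-ethenyl-5-hydroxy-7-oxabicyclo[4.1.0]hept-3-en-2-one | C1=C[C@@](O)(C=C)[C@@H]2O[C@@H]2C1=O | intermediate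
7 | (1S,5S,6R)-5-ethenyl-5-hydroxy-3-iodo-7-oxabicyclo[4.1.0]hept-3-en-2-one | IC1=C[C@@](O)(C=C)[C@@H]2O[C@@H]2C1=O | intermediate
8 | (E)-4-methylpent-2-enal | CC(C)/C=C/C=O | starting material
9 | triethyl 4-phosphonocrotonate, ethyl (E)-4-(diethoxyphosphoryl)but-2-enoate | CCOC(=O)/C=C/CP(=O)(OCC)OCC | starting material
10 | ethyl (2E,4E,6E)-8-methylnona-2,4,6-trienoate | CC(C)/C=C/C=C/C=C/C(=O)OCC | intermediate
11 | (2E,4E,6E)-8-methylnona-2,4,6-trienamide | CC(C)/C=C/C=C/C=C/C(N)=O | intermediate
12 | (2E,4E,6E)-N-[(1S,5S,6R)-5-ethenyl-5-hydroxy-2-oxo-7-oxabicyclo[4.1.0]hept-3-en-3-yl]-8-methylnona-2,4,6-trienamide | CC(C)/C=C/C=C/C=C/C(=O)NC1=C[C@@](O)(C=C)[C@@H]2O[C@@H]2C1=O | intermediate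
13 | ethyl (E)-4-oxobut-2-enoate | CCOC(=O)/C=C/C=O | starting material
14 | ethyl (2E,4E)-5-iodopenta-2,4-dienoate | CCOC(=O)/C=C/C=C/I | intermediate
15 | (2E,4E)-5-iodopenta-2,4-dienoic acid | OC(=O)/C=C/C=C/I | intermediate
16 | 2-amino-3-hydroxycyclopent-2-en-1-one hydrochloride | NC1=C(O)CCC1=O.Cl | starting material
17 | (2E,4E)-N-(2-hydroxy-5-oxocyclopent-1-en-1-yl)-5-iodopenta-2,4-dienamide | I/C=C/C=C/C(=O)NC1=C(O)CCC1=O | intermediate
18 | manumycin G, (2E,4E,6E)-N-[(1S,5S,6R)-5-hydroxy-5-{(1E,3E,5E)-7-[(2-hydroxy-5-oxocyclopent-1-en-1-yl)amino]-7-oxohepta-1,3,5-trien-1-yl}-2-oxo-7-oxabicyclo[4.1.0]hept-3-en-3-yl]-8-methylnona-2,4,6-trienamide | CC(C)/C=C/C=C/C=C/C(=O)NC1=C[C@@](O)(/C=C/C=C/C=C/C(=O)NC2=C(O)CCC2=O)[C@@H]2O[C@@H]2C1=O | target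

## Step count

Total: 11 steps. Longest linear sequence: 6 steps (1 → 2 → 5 → 6 → 7 → 12 → 18, i.e. steps 1, 2, 3, 4, 7, 11). No protecting groups are used.

## Three steps most likely to fail, with fallbacks

**Step 3 (desymmetrising epoxidation).** The risks are over-oxidation to the bis-epoxide, insufficient ee, or poor syn/anti control. The fallback sets out from 2 and returns at 6. The symmetric monoketal 2 is mono-epoxidised under chiral phase-transfer Weitz–Scheffer conditions (N-benzylcinchoninium or N-benzylcinchonidinium chloride, whichever pseudoenantiomer delivers F1; t-BuOOH, NaOH, toluene, 0 °C) to (1R,6S)-5,5-dimethoxy-7-oxabicyclo[4.1.0]hept-3-en-2-one F1, which is recrystallised to raise ee. Vinylmagnesium bromide 3 then adds to the ketone of F1 from the face opposite the oxirane, giving (1R,2S,6S)-2-ethenyl-5,5-dimethoxy-7-oxabicyclo[4.1.0]hept-3-en-2-ol F2 with OH and epoxide syn. Mild acid (montmorillonite K10 or aqueous oxalic acid) removes the ketal and delivers 6. Here the enantio-determining step is a catalyst-controlled epoxidation of a planar dienone and C4 is set by substrate control.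

**Step 7 (Cu-catalysed amidation on the epoxy-iodoenone).** The risks are base-induced decomposition, protodeiodination, or sluggish coupling of the polyene amide. The fallback sets out from 7 and 10 and returns at 12, and brings nitrogen in as azide so that the amide bond is made by acylation instead of by C–N coupling of the amide. Compound 7 is converted with NaN3, CuI, sodium ascorbate and N,N'-dimethylethylenediamine (EtOH/H2O, rt) into (1S,5S,6R)-3-azido-5-ethenyl-5-hydroxy-7-oxabicyclo[4.1.0]hept-3-en-2-one F3. Ester 10 is saponified (LiOH, THF/H2O) to (2E,4E,6E)-8-methylnona-2,4,6-trienoic acid F4. F3 and F4 are then joined in a one-pot Staudinger–Vilarrasa ligation (PMe3, 2,2'-dipyridyl diselenide, toluene, rt), in which the iminophosphorane is acylated by the acid activated in situ, to give 12. The unstable free 2-amino-enone is never generated.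

**Step 11 (late-stage Heck on the complete, sensitive core).** The risks are low conversion, polyene isomerisation, or reaction at other alkenes. The fallback sets out from 12 and returns at 18 and replaces the Heck by a metathesis/cross-coupling pair. Cross-metathesis of the terminal vinyl group of 12 with vinylboronic acid pinacol ester (Hoveyda–Grubbs II, CH2Cl2, 40 °C) gives (2E,4E,6E)-N-[(1S,5S,6R)-5-hydroxy-2-oxo-5-[(E)-2-(4,4,5,5-tetramethyl-1,3,2-dioxaborolan-2-yl)ethenyl]-7-oxabicyclo[4.1.0]hept-3-en-3-yl]-8-methylnona-2,4,6-trienamide F5. Suzuki–Miyaura coupling of F5 with iodide 17 (Pd(PPh3)4, aq. K3PO4, THF, rt, dark) then gives 18 with both alkene geometries retained.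

## Further compounds

F1 | step 3 | (1R,6S)-5,5-dimethoxy-7-oxabicyclo[4.1.0]hept-3-en-2-one | C1=CC(=O)[C@@H]2O[C@@H]2C1(OC)OC
F2 | step 3 | (1R,2S,6S)-2-ethenyl-5,5-dimethoxy-7-oxabicyclo[4.1.0]hept-3-en-2-ol | C1=C[C@@](O)(C=C)[C@@H]2O[C@@H]2C1(OC)OC
F3 | step 7 | (1S,5S,6R)-3-azido-5-ethenyl-5-hydroxy-7-oxabicyclo[4.1.0]hept-3-en-2-one | [N-]=[N+]=NC1=C[C@@](O)(C=C)[C@@H]2O[C@@H]2C1=O
F4 | step 7 | (2E,4E,6E)-8-methylnona-2,4,6-trienoic acid | CC(C)/C=C/C=C/C=C/C(O)=O
F5 | step 11 | (2E,4E,6E)-N-[(1S,5S,6R)-5-hydroxy-2-oxo-5-[(E)-2-(4,4,5,5-tetramethyl-1,3,2-dioxaborolan-2-yl)ethenyl]-7-oxabicyclo[4.1.0]hept-3-en-3-yl]-8-methylnona-2,4,6-trienamide | CC(C)/C=C/C=C/C=C/C(=O)NC1=C[C@@](O)(/C=C/B3OC(C)(C)C(C)(C)O3)[C@@H]2O[C@@H]2C1=O
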